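**Plan**

Germacrane numbering (C1–C15, lactone carbonyl C12) is used throughout. Retrosynthetically the C8 angelate and C11 acetate are removed and the C10 methyl is traced to an enol triflate. The ten-membered ring is then unravelled by a retro-[3,3] shift: it holds the 1,5-diene C10=C1–C2–C3–C4=C5, so cutting C2–C3 while re-forming C5–C10 gives a trans-1-vinyl-2-isopropenylcyclohexanol (ring C5–C10) that already carries the all-cis C6–O/C7–C11/C8–O triad and the 6,12-lactone.
The cyclohexanol is cut at C10–C1 (vinyl addition to a ketone), C5–C10 (carbonyl-ene), C8–C9 (acetate aldol) and C6–C7 (anti-aldol), leading to (R)-citramalic acid, 3-methylbut-2-enal, S-ethyl thioacetate, vinylmagnesium bromide and angelic acid.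
Forward ring order: dioxolanone (protecting ring), cyclohexane by ene closure, γ-lactone O6–C12 by acyl transfer from the dioxolanone, and last the ten-membered carbocycle by ring expansion; nothing is macrocyclised.
Stereochemistry: C11 from citramalic acid; C6 and C7 from an auxiliary-controlled anti-aldol; C8 from a reagent-controlled Mukaiyama aldol matched with Felkin–Anh bias; the 1(10)E and 4E alkenes from the chair transition state of the trans-diequatorial dialkenylcyclohexanol, kept in the methylation; the Z ester from angelic acid.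

Key step: step 14

Assumption: the facial preferences known for the magnesium-catalysed thiazolidinethione anti-aldol and for the chiral tin promoter with simple substrates are taken to hold for these hindered ones, and the auxiliary and diamine enantiomers named below are the ones predicted on that basis.

**Route**

Step 1
Reactants: 1 (R)-citramalic acid
Product: 2 2-[(4R)-2,2,4-trimethyl-5-oxo-1,3-dioxolan-4-yl]acetic acid
Conditions: Me2C(OMe)2, PPTS (cat.), acetone, rt
Reagents that add atoms: 2,2-dimethoxypropane, COC(C)(C)OC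
Why: Acid-catalysed transketalisation (acetonide formation of an α-hydroxy acid) ties the tertiary hydroxyl and the adjacent carboxyl into the favoured five-membered dioxolanone, leaves the distal carboxyl free and does not touch the C11 stereocentre.

Step 2
Reactants: 2 2-[(4R)-2,2,4-trimethyl-5-oxo-1,3-dioxolan-4-yl]acetic acid; 3 (4R)-4-benzyl-1,3-thiazolidine-2-thione
Product: 4 (4R)-4-benzyl-3-{2-[(4R)-2,2,4-trimethyl-5-oxo-1,3-dioxolan-4-yl]acetyl}-1,3-thiazolidine-2-thione
Conditions: DCC, DMAP (cat.), CH2Cl2, 0 °C to rt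
Reagents that add atoms: none
Why: Carbodiimide (Steglich-type) N-acylation of the thiazolidinethione by the free side-chain acid runs under neutral conditions that leave the dioxolanone and C11 unchanged.

Step 3
Reactants: 4 (4R)-4-benzyl-3-{2-[(4R)-2,2,4-trimethyl-5-oxo-1,3-dioxolan-4-yl]acetyl}-1,3-thiazolidine-2-thione; 5 3-methylbut-2-enal
Product: 7 (4R)-4-benzyl-3-{(2S,3R)-3-hydroxy-5-methyl-2-[(4R)-2,2,4-trimethyl-5-oxo-1,3-dioxolan-4-yl]hex-4-enoyl}-1,3-thiazolidine-2-thione, via trimethylsilyl ether 6 (not isolated)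
Conditions: MgBr2·OEt2 (0.2 equiv), Et3N, TMSCl, EtOAc, rt; then 1 M HCl/THF, 0 °C
Reagents that add atoms: none
Why: In this magnesium-halide-catalysed direct anti-aldol reaction of an N-acylthiazolidinethione (soft enolisation, turnover by silylation of the aldolate) the Z enolate should add to the enal through a closed boat-like transition state on the face away from the benzyl group of the dipole-opposed rotamer, which sets C6 (R) and C7 (S) in the anti relationship, and the brief acid treatment removes only the labile TMS group.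

Step 4
Reactants: 7 anti-aldol alcohol
Product: 8 (4R)-4-benzyl-3-{(2S,3R)-5-methyl-3-[(triethylsilyl)oxy]-2-[(4R)-2,2,4-trimethyl-5-oxo-1,3-dioxolan-4-yl]hex-4-enoyl}-1,3-thiazolidine-2-thione
Conditions: TESOTf, 2,6-lutidine, CH2Cl2, −78 °C
Reagents that add atoms: triethylsilyl trifluoromethanesulfonate, CC[Si](CC)(CC)OS(=O)(=O)C(F)(F)F
Why: Silylation of the secondary allylic alcohol with a silyl triflate and a hindered base is fast and non-epimerising at low temperature and removes the free hydroxyl that could otherwise lactonise onto the dioxolanone.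

Step 5
Reactants: 8 TES-protected aldol imide
Product: 9 (2S,3R)-5-methyl-3-[(triethylsilyl)oxy]-2-[(4R)-2,2,4-trimethyl-5-oxo-1,3-dioxolan-4-yl]hex-4-enal
Conditions: i-Bu2AlH, CH2Cl2, −78 °C; aq. potassium sodium tartrate
Reagents that add atoms: none
Why: Hydride reduction of the highly activated N-acylthiazolidinethione gives an aluminium hemithioaminal that is stable at −78 °C and collapses to the aldehyde only on work-up, faster than the hindered dioxolanone ester is attacked, so the C8 aldehyde should form directly without epimerising C7.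

Step 6
Reactants: 10 S-ethyl ethanethioate
Product: 11 1-(ethylsulfanyl)-1-[(trimethylsilyl)oxy]ethene
Conditions: LiN(i-Pr)2, THF, −78 °C; TMSCl
Reagents that add atoms: chlorotrimethylsilane, C[Si](C)(C)Cl
Why: Kinetic deprotonation of the thioester and O-silylation of the lithium enolate is the standard way to the ketene silyl thioacetal.

Step 7
Reactants: 9 C8 aldehyde; 11 1-(ethylsulfanyl)-1-[(trimethylsilyl)oxy]ethene
Product: 12 S-ethyl (3S,4S,5R)-3-hydroxy-7-methyl-5-[(triethylsilyl)oxy]-4-[(4R)-2,2,4-trimethyl-5-oxo-1,3-dioxolan-4-yl]oct-6-enethioate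
Conditions: Sn(OTf)2, (S)-1-methyl-2-[(naphthalen-1-ylamino)methyl]pyrrolidine, Bu3SnF, CH2Cl2, −78 °C; aq. NaHCO3
Reagents that add atoms: none
Why: In this Mukaiyama aldol addition, promoted by a chiral divalent-tin triflate–diamine Lewis acid with fluoride activation of the ketene acetal, the promoter should direct the acetate nucleophile to the si face of the C8 aldehyde, which is also the Felkin–Anh face when the quaternary C11 branch lies anti to the nucleophile, so reagent and substrate control are matched in setting C8 (S).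

Step 8
Reactants: 12 β-hydroxy thioester
Product: 13 S-ethyl (3S,4S,5R)-3-[(4-methoxybenzyl)oxy]-7-methyl-5-[(triethylsilyl)oxy]-4-[(4R)-2,2,4-trimethyl-5-oxo-1,3-dioxolan-4-yl]oct-6-enethioate
Conditions: 2-(4-methoxybenzyloxy)-4-methylquinoline, MeOTf, MgO, PhCF3, 0 °C to rt
Reagents that add atoms: 2-(4-methoxybenzyloxy)-4-methylquinoline, COc1ccc(COc2cc(C)c3ccccc3n2)cc1
Why: PMB transfer from the N-methylquinolinium salt formed in situ (neutral benzyl-type etherification with MgO as acid scavenger) protects the hindered C8 hydroxyl without base, so no retro-aldol or elimination, and without acid strong enough to ionise the allylic silyl ether or to trigger lactonisation onto the dioxolanone.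

Step 9
Reactants: 13 PMB-protected thioester
Product: 14 (3S,4S,5R)-3-[(4-methoxybenzyl)oxy]-7-methyl-5-[(triethylsilyl)oxy]-4-[(4R)-2,2,4-trimethyl-5-oxo-1,3-dioxolan-4-yl]oct-6-enal
Conditions: Et3SiH, Pd/C (10%), acetone, rt
Reagents that add atoms: none
Why: In the Fukuyama reduction zerovalent palladium inserts into the C–S bond and the silane delivers hydride, which converts the thioester into the C10 aldehyde while the dioxolanone, both ethers and the trisubstituted alkene stay untouched.

Step 10
Reactants: 14 C10 aldehyde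
Product: 15 (1S,2R,3R,4S,5S)-5-[(4-methoxybenzyl)oxy]-2-(prop-1-en-2-yl)-3-[(triethylsilyl)oxy]-4-[(4R)-2,2,4-trimethyl-5-oxo-1,3-dioxolan-4-yl]cyclohexan-1-ol
Conditions: Me2AlCl, CH2Cl2, −78 to −40 °C
Reagents that add atoms: none
Why: In this Lewis-acid-promoted intramolecular carbonyl-ene reaction of the citronellal-to-isopulegol kind C5 of the trisubstituted alkene adds to the complexed aldehyde and an allylic methyl hydrogen passes to oxygen through a chair in which the bulky C7 group is equatorial and O6 and O8 are axial, which closes ring C5–C10 with the isopropenyl group equatorial at C5 and the new hydroxyl equatorial at C10, the latter being of no consequence because it is oxidised next.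

Step 11
Reactants: 15 2-isopropenylcyclohexanol
Product: 16 (2S,3S,4S,5S)-5-[(4-methoxybenzyl)oxy]-2-(prop-1-en-2-yl)-3-[(triethylsilyl)oxy]-4-[(4R)-2,2,4-trimethyl-5-oxo-1,3-dioxolan-4-yl]cyclohexan-1-one
Conditions: Dess–Martin periodinane, NaHCO3, CH2Cl2, 0 °C to rt
Reagents that add atoms: none
Why: Buffered Dess–Martin oxidation converts the secondary alcohol into the C10 ketone under non-basic conditions, so the epimerisable C5 centre and the two β-alkoxy groups (C6, C8) are not exposed to elimination.

Step 12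
Reactants: 16 C10 ketone; 17 vinylmagnesium bromide
Product: 19 (1S,2S,3R,4S,5S)-1-ethenyl-5-[(4-methoxybenzyl)oxy]-2-(prop-1-en-2-yl)-3-[(triethylsilyl)oxy]-4-[(4R)-2,2,4-trimethyl-5-oxo-1,3-dioxolan-4-yl]cyclohexan-1-ol, via vinylcerium dichloride 18 (not isolated)
Conditions: CeCl3 (anhydrous), THF, −78 °C; then 16, −78 °C
Reagents that add atoms: none
Why: The weakly basic organocerium reagent adds 1,2 to the ketone without enolisation, β-elimination or attack on the dioxolanone, and it should enter equatorially because the axial trajectory is blocked by the syn-axial C6 and C8 oxygen substituents, which sets C10 with the vinyl group trans to the isopropenyl group and the hydroxyl axial.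

Step 13
Reactants: 19 vinyl carbinol
Product: 21 (3R,3aS,4S,6S,7S,7aR)-6-ethenyl-3,6-dihydroxy-4-[(4-methoxybenzyl)oxy]-3-methyl-7-(prop-1-en-2-yl)hexahydro-1-benzofuran-2(3H)-one, via C6 alcohol 20 (not isolated)
Conditions: Bu4NF, THF, 0 °C to rt
Reagents that add atoms: none
Why: Fluoride desilylation frees the C6 alkoxide, which attacks the neighbouring dioxolanone carbonyl in a five-membered acyl transfer that expels acetone and the C11 hydroxyl and gives the cis-fused γ-lactone without touching a stereocentre, and this is done only now because a β-acyloxy ketone at the stage of 16 would eliminate.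

Step 14
Reactants: 21 trans-1-vinyl-2-isopropenylcyclohexanol lactone
Product: 23 (6R,7S,8S,11R)-11-hydroxy-8-(4-methoxybenzyloxy)-10-(trifluoromethanesulfonyloxy)-14-norgermacra-1(10),4E-dien-12,6-olide (C9 and C2 trans across C10=C1), via ten-membered potassium enolate 22 (not isolated)
Conditions: KH (4 equiv), 18-crown-6, THF, 0 °C to rt; then PhNTf2, −78 to 0 °C
Reagents that add atoms: N-phenylbis(trifluoromethanesulfonimide), O=S(=O)(N(c1ccccc1)S(=O)(=O)C(F)(F)F)C(F)(F)F
Why: Double deprotonation gives the C10/C11 dialkoxide, and the C10 oxyanion accelerates a concerted [3,3] sigmatropic shift (anionic oxy-Cope rearrangement, the known ring expansion of trans-1,2-dialkenylcyclohexanols to cyclodec-5-enone enolates) in which C2 bonds to C3 while C5–C10 breaks. The ten-membered carbocycle is therefore not closed end to end but arises by four-carbon ring expansion of the cyclohexane through a six-membered chair transition state, and the γ-lactone is carried through unchanged. No new stereocentre is formed (C5 and C10 become trigonal); the elements created are the two ring alkenes, both fixed by the chair in which vinyl and isopropenyl are equatorial and the oxyanion is axial, so that C9/C2 and C6/C3 end up trans. Enolate formation makes the step irreversible and places the enolate regiospecifically at C10=C1, so O-sulfonylation at −78 °C should give a single enol triflate with the geometry retained. The selectivity needed is the trans-diequatorial arrangement of the two alkenyl groups, secured in step 12, together with base tolerance, secured by the quaternary C11 (no lactone α-hydrogen), by the benzyl-type rather than silyl ether at C8 (no silyl shift to O10) and by the C11 alkoxide, which deactivates the lactone carbonyl and is sulfonylated far more slowly than the enolate.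

Step 15
Reactants: 23 enol triflate
Product: 24 (1(10)E,4E,6R,7S,8S,11R)-11-hydroxy-8-(4-methoxybenzyloxy)germacra-1(10),4-dien-12,6-olide
Conditions: MeZnCl, Pd(PPh3)4 (5 mol%), THF, rt
Reagents that add atoms: methylzinc chloride, C[Zn]Cl
Why: Negishi coupling of the enol triflate proceeds with retention of alkene geometry and installs the C10 methyl, the mild organozinc tolerating the lactone and the free hydroxyl, while room temperature keeps zerovalent palladium from ionising the hindered allylic C6 lactone oxygen.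

Step 16
Reactants: 24 germacradienolide C11 alcohol
Product: 25 (1(10)E,4E,6R,7S,8S,11R)-11-acetoxy-8-(4-methoxybenzyloxy)germacra-1(10),4-dien-12,6-olide
Conditions: Ac2O, Et3N, DMAP, CH2Cl2, rt
Reagents that add atoms: acetic anhydride, CC(=O)OC(C)=O
Why: Nucleophilic catalysis by DMAP acylates the tertiary α-hydroxy-lactone hydroxyl under basic, acid-free conditions, which avoids transannular cyclisation of the 1(10),4-diene.

Step 17
Reactants: 25 C11 acetate
Product: 26 (1(10)E,4E,6R,7S,8S,11R)-11-acetoxy-8-hydroxygermacra-1(10),4-dien-12,6-olide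
Conditions: DDQ, CH2Cl2/pH 7 phosphate buffer, 0 °C
Reagents that add atoms: none
Why: Oxidative cleavage of the electron-rich PMB ether by single-electron transfer to the quinone and hydrolysis of the oxocarbenium ion frees the C8 hydroxyl under buffered conditions that spare the diene, the lactone and the acetate, whose trans disposition to C8 on the lactone ring disfavours acyl migration.

Step 18
Reactants: 26 C8 alcohol; 27 angelic acid
Product: 29 (1(10)E,4E,6R,7S,8S,11R)-11-acetoxy-8-angeloyloxygermacra-1(10),4-dien-12,6-olide (CNP0144564.1), via mixed anhydride 28 (not isolated)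
Conditions: 2,4,6-Cl3C6H2COCl, Et3N, toluene, rt; then 26, toluene, 75 °C
Reagents that add atoms: none
Why: Yamaguchi-type esterification through the angelic 2,4,6-trichlorobenzoic mixed anhydride, run without a nucleophilic catalyst, should acylate the hindered secondary alcohol at the less hindered angeloyl carbonyl and avoids the addition–elimination pathway that isomerises the Z ester to the tiglate.

**Compound list**

1 | (R)-citramalic acid [(2R)-2-hydroxy-2-methylbutanedioic acid] | OC(=O)[C@](C)(O)CC(=O)O | starting material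
2 | 2-[(4R)-2,2,4-trimethyl-5-oxo-1,3-dioxolan-4-yl]acetic acid | OC(=O)C[C@@]1(C)OC(C)(C)OC1=O | intermediate
3 | (4R)-4-benzyl-1,3-thiazolidine-2-thione | S=C1N[C@H](Cc2ccccc2)CS1 | starting material
4 | (4R)-4-benzyl-3-{2-[(4R)-2,2,4-trimethyl-5-oxo-1,3-dioxolan-4-yl]acetyl}-1,3-thiazolidine-2-thione | O=C(C[C@@]1(C)OC(C)(C)OC1=O)N1C(=S)SC[C@H]1Cc1ccccc1 | intermediate
5 | 3-methylbut-2-enal | CC(C)=CC=O | starting material
6 | trimethylsilyl ether of anti-aldol adduct 7 (C6–OTMS) | CC(C)=C[C@@H](O[Si](C)(C)C)[C@@H]([C@@]1(C)OC(C)(C)OC1=O)C(=O)N1C(=S)SC[C@H]1Cc1ccccc1 | intermediate (not isolated)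
7 | (4R)-4-benzyl-3-{(2S,3R)-3-hydroxy-5-methyl-2-[(4R)-2,2,4-trimethyl-5-oxo-1,3-dioxolan-4-yl]hex-4-enoyl}-1,3-thiazolidine-2-thione | CC(C)=C[C@@H](O)[C@@H]([C@@]1(C)OC(C)(C)OC1=O)C(=O)N1C(=S)SC[C@H]1Cc1ccccc1 | intermediate
8 | (4R)-4-benzyl-3-{(2S,3R)-5-methyl-3-[(triethylsilyl)oxy]-2-[(4R)-2,2,4-trimethyl-5-oxo-1,3-dioxolan-4-yl]hex-4-enoyl}-1,3-thiazolidine-2-thione | CC(C)=C[C@@H](O[Si](CC)(CC)CC)[C@@H]([C@@]1(C)OC(C)(C)OC1=O)C(=O)N1C(=S)SC[C@H]1Cc1ccccc1 | intermediate
9 | (2S,3R)-5-methyl-3-[(triethylsilyl)oxy]-2-[(4R)-2,2,4-trimethyl-5-oxo-1,3-dioxolan-4-yl]hex-4-enal | CC(C)=C[C@@H](O[Si](CC)(CC)CC)[C@@H]([C@@]1(C)OC(C)(C)OC1=O)C=O | intermediate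
10 | S-ethyl ethanethioate (S-ethyl thioacetate) | CC(=O)SCC | starting material
11 | 1-(ethylsulfanyl)-1-[(trimethylsilyl)oxy]ethene | C=C(O[Si](C)(C)C)SCC | intermediate
12 | S-ethyl (3S,4S,5R)-3-hydroxy-7-methyl-5-[(triethylsilyl)oxy]-4-[(4R)-2,2,4-trimethyl-5-oxo-1,3-dioxolan-4-yl]oct-6-enethioate | CC(C)=C[C@@H](O[Si](CC)(CC)CC)[C@@H]([C@@]1(C)OC(C)(C)OC1=O)[C@H](CC(=O)SCC)O | intermediate
13 | S-ethyl (3S,4S,5R)-3-[(4-methoxybenzyl)oxy]-7-methyl-5-[(triethylsilyl)oxy]-4-[(4R)-2,2,4-trimethyl-5-oxo-1,3-dioxolan-4-yl]oct-6-enethioate | CC(C)=C[C@@H](O[Si](CC)(CC)CC)[C@@H]([C@@]1(C)OC(C)(C)OC1=O)[C@H](CC(=O)SCC)OCc1ccc(OC)cc1 | intermediate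
14 | (3S,4S,5R)-3-[(4-methoxybenzyl)oxy]-7-methyl-5-[(triethylsilyl)oxy]-4-[(4R)-2,2,4-trimethyl-5-oxo-1,3-dioxolan-4-yl]oct-6-enal | CC(C)=C[C@@H](O[Si](CC)(CC)CC)[C@@H]([C@@]1(C)OC(C)(C)OC1=O)[C@H](CC=O)OCc1ccc(OC)cc1 | intermediate
15 | (1S,2R,3R,4S,5S)-5-[(4-methoxybenzyl)oxy]-2-(prop-1-en-2-yl)-3-[(triethylsilyl)oxy]-4-[(4R)-2,2,4-trimethyl-5-oxo-1,3-dioxolan-4-yl]cyclohexan-1-ol (ring = C10, C5, C6, C7, C8, C9) | O[C@H]1C[C@H](OCc2ccc(OC)cc2)[C@H]([C@@]2(C)OC(C)(C)OC2=O)[C@H](O[Si](CC)(CC)CC)[C@@H]1C(C)=C | intermediate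
16 | (2S,3S,4S,5S)-5-[(4-methoxybenzyl)oxy]-2-(prop-1-en-2-yl)-3-[(triethylsilyl)oxy]-4-[(4R)-2,2,4-trimethyl-5-oxo-1,3-dioxolan-4-yl]cyclohexan-1-one | O=C1C[C@H](OCc2ccc(OC)cc2)[C@H]([C@@]2(C)OC(C)(C)OC2=O)[C@H](O[Si](CC)(CC)CC)[C@@H]1C(C)=C | intermediate
17 | vinylmagnesium bromide | C=C[Mg]Br | starting material
18 | vinylcerium dichloride | C=C[Ce](Cl)Cl | intermediate (not isolated)
19 | (1S,2S,3R,4S,5S)-1-ethenyl-5-[(4-methoxybenzyl)oxy]-2-(prop-1-en-2-yl)-3-[(triethylsilyl)oxy]-4-[(4R)-2,2,4-trimethyl-5-oxo-1,3-dioxolan-4-yl]cyclohexan-1-ol (vinyl trans to isopropenyl) | C=C[C@@]1(O)C[C@H](OCc2ccc(OC)cc2)[C@H]([C@@]2(C)OC(C)(C)OC2=O)[C@H](O[Si](CC)(CC)CC)[C@@H]1C(C)=C | intermediate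
20 | (1S,2S,3R,4R,5S)-1-ethenyl-5-[(4-methoxybenzyl)oxy]-2-(prop-1-en-2-yl)-4-[(4R)-2,2,4-trimethyl-5-oxo-1,3-dioxolan-4-yl]cyclohexane-1,3-diol | C=C[C@@]1(O)C[C@H](OCc2ccc(OC)cc2)[C@H]([C@@]2(C)OC(C)(C)OC2=O)[C@H](O)[C@@H]1C(C)=C | intermediate (not isolated)
21 | (3R,3aS,4S,6S,7S,7aR)-6-ethenyl-3,6-dihydroxy-4-[(4-methoxybenzyl)oxy]-3-methyl-7-(prop-1-en-2-yl)hexahydro-1-benzofuran-2(3H)-one (cis-fused 6,12-lactone) | C=C[C@@]1(O)C[C@H](OCc2ccc(OC)cc2)[C@H]2[C@H](OC(=O)[C@]2(C)O)[C@@H]1C(C)=C | intermediate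
22 | dipotassium salt of the ten-membered C10 enolate / C11 alkoxide (C10=C1 enolate, 4E alkene, lactone intact) | COc1ccc(CO[C@H]2C/C([O-])=C/CC/C(C)=C/[C@H]3OC(=O)[C@](C)([O-])[C@@H]23)cc1.[K+].[K+] | intermediate (not isolated)
23 | (6R,7S,8S,11R)-11-hydroxy-8-(4-methoxybenzyloxy)-10-(trifluoromethanesulfonyloxy)-14-norgermacra-1(10),4E-dien-12,6-olide (C9 and C2 trans across C10=C1) | COc1ccc(CO[C@H]2C/C(OS(=O)(=O)C(F)(F)F)=C/CC/C(C)=C/[C@H]3OC(=O)[C@](C)(O)[C@@H]23)cc1 | intermediate
24 | (1(10)E,4E,6R,7S,8S,11R)-11-hydroxy-8-(4-methoxybenzyloxy)germacra-1(10),4-dien-12,6-olide | COc1ccc(CO[C@H]2C/C(C)=C/CC/C(C)=C/[C@H]3OC(=O)[C@](C)(O)[C@@H]23)cc1 | intermediate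
25 | (1(10)E,4E,6R,7S,8S,11R)-11-acetoxy-8-(4-methoxybenzyloxy)germacra-1(10),4-dien-12,6-olide | COc1ccc(CO[C@H]2C/C(C)=C/CC/C(C)=C/[C@H]3OC(=O)[C@](C)(OC(C)=O)[C@@H]23)cc1 | intermediate
26 | (1(10)E,4E,6R,7S,8S,11R)-11-acetoxy-8-hydroxygermacra-1(10),4-dien-12,6-olide | O[C@H]1C/C(C)=C/CC/C(C)=C/[C@H]2OC(=O)[C@](C)(OC(C)=O)[C@@H]12 | intermediate
27 | angelic acid [(Z)-2-methylbut-2-enoic acid] | C/C=C(/C)C(=O)O | starting material
28 | angelic 2,4,6-trichlorobenzoic anhydride | C/C=C(/C)C(=O)OC(=O)c1c(Cl)cc(Cl)cc1Cl | intermediate (not isolated)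
29 | (1(10)E,4E,6R,7S,8S,11R)-11-acetoxy-8-angeloyloxygermacra-1(10),4-dien-12,6-olide (CNP0144564.1) | C/C=C(/C)C(=O)O[C@H]1C/C(C)=C/CC/C(C)=C/[C@H]2OC(=O)[C@](C)(OC(C)=O)[C@@H]12 | target

**Step count**

Total: 18 steps. Longest linear sequence: 17 steps (steps 1–5 and 7–18, from (R)-citramalic acid); step 6 is the only side-branch step.

**Steps most likely to fail**

Step 3 (anti-aldol). The magnesium enolate of 4 carries the dioxolanone oxygen β to the enolate carbon and a neopentyl-like branch. It may therefore fragment by β-elimination with opening of the dioxolanone, or add so slowly at room temperature that the anti and facial selectivity erode. The fallback leaves the route at 2 and returns at 9. Acid 2 is coupled with 2-methylpropane-2-thiol (DCC, DMAP) to give S-tert-butyl 2-[(4R)-2,2,4-trimethyl-5-oxo-1,3-dioxolan-4-yl]ethanethioate F1. Enolisation at −78 °C with a menthone-derived bis(menthylmethyl)bromoborane of the appropriate antipode and Et3N gives the E enol borinate, which should add to 5 through a closed chair transition state under reagent control to give S-tert-butyl (2S,3R)-3-hydroxy-5-methyl-2-[(4R)-2,2,4-trimethyl-5-oxo-1,3-dioxolan-4-yl]hex-4-enethioate F2. Silylation (TESOTf, 2,6-lutidine) gives the triethylsilyl ether F3, and i-Bu2AlH at −78 °C reduces the thioester to aldehyde 9.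

Step 7 (acetate aldol at C8). The two α-branches of the very hindered aldehyde 9 are of similar size, so the intrinsic facial bias may be weak or opposed. The chiral promoter may then fail to override it or to bring about conversion, and C7 may epimerise on prolonged exposure. The fallback leaves the route at 9 and returns at 14, replacing reagent control by auxiliary control. The chlorotitanium enolate of (4R)-3-acetyl-4-isopropyl-1,3-thiazolidine-2-thione (TiCl4, i-Pr2NEt, CH2Cl2, −78 °C) should add to 9 through a chelated chair on the si face. This gives (4R)-3-{(3S,4S,5R)-3-hydroxy-7-methyl-5-[(triethylsilyl)oxy]-4-[(4R)-2,2,4-trimethyl-5-oxo-1,3-dioxolan-4-yl]oct-6-enoyl}-4-isopropyl-1,3-thiazolidine-2-thione F4. Etherification as in step 8 gives its 4-methoxybenzyl ether F5, and i-Bu2AlH at −78 °C then delivers aldehyde 14 directly, which also makes the thioester reduction unnecessary.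

Step 14 (ring expansion and trapping). Three processes may compete: sulfonylation of the C11 alkoxide, proton transfer within the enolate followed by β-elimination of the C8 ether, and poor solubility or slow rearrangement of the dianion. The fallback leaves the route at 21 and returns at 24, rearranging a mono-alkoxide with C11 masked. The exposed C11 hydroxyl of 21 is silylated in preference to the shielded axial C10 hydroxyl (TESOTf, 2,6-lutidine, −78 °C) to give the C11 triethylsilyl ether of the vinyl carbinol lactone F6. KH/18-crown-6 followed by PhNTf2 should then give the C11-silylated enol triflate F7. Negishi methylation as in step 15 gives the C11-silylated germacradienolide F8, and Bu4NF buffered with AcOH removes the silyl group to give 24.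

**Further compounds**

F1 | step 3 | S-tert-butyl 2-[(4R)-2,2,4-trimethyl-5-oxo-1,3-dioxolan-4-yl]ethanethioate | CC(C)(C)SC(=O)C[C@@]1(C)OC(C)(C)OC1=O
F2 | step 3 | S-tert-butyl (2S,3R)-3-hydroxy-5-methyl-2-[(4R)-2,2,4-trimethyl-5-oxo-1,3-dioxolan-4-yl]hex-4-enethioate | CC(C)=C[C@@H](O)[C@@H]([C@@]1(C)OC(C)(C)OC1=O)C(=O)SC(C)(C)C
F3 | step 3 | S-tert-butyl (2S,3R)-5-methyl-3-[(triethylsilyl)oxy]-2-[(4R)-2,2,4-trimethyl-5-oxo-1,3-dioxolan-4-yl]hex-4-enethioate | CC(C)=C[C@@H](O[Si](CC)(CC)CC)[C@@H]([C@@]1(C)OC(C)(C)OC1=O)C(=O)SC(C)(C)C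
F4 | step 7 | (4R)-3-{(3S,4S,5R)-3-hydroxy-7-methyl-5-[(triethylsilyl)oxy]-4-[(4R)-2,2,4-trimethyl-5-oxo-1,3-dioxolan-4-yl]oct-6-enoyl}-4-isopropyl-1,3-thiazolidine-2-thione | CC(C)=C[C@@H](O[Si](CC)(CC)CC)[C@@H]([C@@]1(C)OC(C)(C)OC1=O)[C@H](CC(=O)N1C(=S)SC[C@H]1C(C)C)O
F5 | step 7 | 4-methoxybenzyl ether of F4 (C8–OPMB) | CC(C)=C[C@@H](O[Si](CC)(CC)CC)[C@@H]([C@@]1(C)OC(C)(C)OC1=O)[C@H](CC(=O)N1C(=S)SC[C@H]1C(C)C)OCc1ccc(OC)cc1
F6 | step 14 | C11 triethylsilyl ether of 21 | C=C[C@@]1(O)C[C@H](OCc2ccc(OC)cc2)[C@H]2[C@H](OC(=O)[C@]2(C)O[Si](CC)(CC)CC)[C@@H]1C(C)=C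
F7 | step 14 | C11 triethylsilyl ether of enol triflate 23 | COc1ccc(CO[C@H]2C/C(OS(=O)(=O)C(F)(F)F)=C/CC/C(C)=C/[C@H]3OC(=O)[C@](C)(O[Si](CC)(CC)CC)[C@@H]23)cc1
F8 | step 14 | C11 triethylsilyl ether of 24 | COc1ccc(CO[C@H]2C/C(C)=C/CC/C(C)=C/[C@H]3OC(=O)[C@](C)(O[Si](CC)(CC)CC)[C@@H]23)cc1
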